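**Assumption:** (R)-(+)-danshensu is bought as the free acid in its natural R configuration.

**Retrosynthetic overview**
1. The C3 carbinol comes from (R)-danshensu 1 and ring A from resorcinol 2. Cutting the C4–C4a aryl ketone bond leads back to these two and is made first, giving the open-chain α-hydroxydihydrochalcone 3.
2. The key disconnection is O1–C2 of the pyranone ring. It is closed by anodic oxidation of the catechol of 3 (o-quinone 4, then p-quinone methide 5, then 6-exo phenol addition) to (2R,3R)-fustin 6, with C2 set by C3.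
3. The last disconnection is the 7-O–geranyl ether, from 6 and geranyl bromide 7, giving target 8.
4. Ring order: both benzene rings are bought; the only ring made is the heterocyclic C ring (step 2).

**Step 1**
Reactants: 1 (R)-danshensu [(2R)-3-(3,4-dihydroxyphenyl)-2-hydroxypropanoic acid]; 2 resorcinol
Product: 3 (2R)-1-(2,4-dihydroxyphenyl)-3-(3,4-dihydroxyphenyl)-2-hydroxypropan-1-one
Conditions: 2 (3 equiv), BF3·OEt2 (neat, 8 equiv), 60 °C, 3 h, N2; then ice-water, EtOAc
Reagents that add atoms: none
Why: Friedel–Crafts (Nencki/Hoesch-type) C-acylation with the free acid, in which BF3 activates the α-hydroxy acid as an acyloxyboron species, the far more nucleophilic resorcinol is acylated at C4 (ortho to one OH, para to the other), and the carbinol centre takes no part in bond making so its R configuration is carried through.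

**Step 2**
Reactants: 3 (2R)-1-(2,4-dihydroxyphenyl)-3-(3,4-dihydroxyphenyl)-2-hydroxypropan-1-one
Product: 6 (2R,3R)-fustin [(2R,3R)-2-(3,4-dihydroxyphenyl)-3,7-dihydroxy-2,3-dihydro-4H-chromen-4-one], via o-quinone 4 (not isolated), via p-quinone methide 5 (not isolated)
Conditions: undivided cell, graphite-felt anode, Pt cathode, +0.45 V vs Ag/AgCl, 2.0–2.1 F/mol, 5 mM in MeCN/0.2 M Na phosphate buffer pH 6.5 (1:3), N2, 20 °C
Reagents that add atoms: none
Why: Proposed new method: at this potential only the catechol is oxidised (2 e−/2 H+) to o-quinone 4, whose vinylogously acidic benzylic C–H lets buffer-catalysed tautomerisation give p-quinone methide 5, and the 2'-OH then adds 6-exo-trig to the methide carbon (re-aromatising the catechol) through a chair-like transition state with the C3–OH and the aryl group both equatorial, so the purchased C3 centre sets C2 as 2,3-trans (2R), which is also the thermodynamic isomer because the addition is reversible; the closest known reaction types are anodic catechol oxidation with nucleophile trapping of the o-quinone, the o-quinone to p-quinone methide tautomerism of 4-alkylcatechols, and the DDQ oxidative cyclisation of 1,3-diarylpropanes to flavans, none of which has been shown to close a dihydroflavonol ring from an α-hydroxydihydrochalcone.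

**Step 3**
Reactants: 6 (2R,3R)-fustin; 7 geranyl bromide [(2E)-1-bromo-3,7-dimethylocta-2,6-diene]
Product: 8 (2R,3R)-2-(3,4-dihydroxyphenyl)-7-{[(2E)-3,7-dimethylocta-2,6-dien-1-yl]oxy}-3-hydroxy-2,3-dihydro-4H-chromen-4-one (target)
Conditions: 7 (1.05 equiv), CsHCO3 (1.3 equiv), DMF, 40 °C, N2, 6 h
Reagents that add atoms: none
Why: Williamson ether synthesis in which hydrogencarbonate deprotonates only the 7-OH (para to the ketone, pKa about 7.5, against about 9.3 for the catechol), so SN2 attack on the primary allylic bromide gives the 7-O-geranyl ether with the E-alkene and both stereocentres untouched.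

**Compound list**
1 | (R)-danshensu, (2R)-3-(3,4-dihydroxyphenyl)-2-hydroxypropanoic acid | O=C(O)[C@H](O)Cc1ccc(O)c(O)c1 | starting material
2 | resorcinol | Oc1cccc(O)c1 | starting material
3 | (2R)-1-(2,4-dihydroxyphenyl)-3-(3,4-dihydroxyphenyl)-2-hydroxypropan-1-one | O=C([C@H](O)Cc1ccc(O)c(O)c1)c1ccc(O)cc1O | intermediate
4 | 4-[(2R)-3-(2,4-dihydroxyphenyl)-2-hydroxy-3-oxopropyl]cyclohexa-3,5-diene-1,2-dione (o-quinone of 3) | O=C([C@H](O)CC1=CC(=O)C(=O)C=C1)c1ccc(O)cc1O | intermediate (not isolated)
5 | 4-[(2R)-3-(2,4-dihydroxyphenyl)-2-hydroxy-3-oxopropylidene]-2-hydroxycyclohexa-2,5-dien-1-one (p-quinone methide, alkene geometry not defined) | O=C([C@H](O)C=C1C=CC(=O)C(O)=C1)c1ccc(O)cc1O | intermediate (not isolated)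
6 | (2R,3R)-fustin, (2R,3R)-2-(3,4-dihydroxyphenyl)-3,7-dihydroxy-2,3-dihydro-4H-chromen-4-one (2,3-trans) | Oc1ccc2c(c1)O[C@H](c1ccc(O)c(O)c1)[C@@H](O)C2=O | intermediate
7 | geranyl bromide, (2E)-1-bromo-3,7-dimethylocta-2,6-diene | CC(C)=CCC/C(C)=C/CBr | starting material
8 | (2R,3R)-2-(3,4-dihydroxyphenyl)-7-{[(2E)-3,7-dimethylocta-2,6-dien-1-yl]oxy}-3-hydroxy-2,3-dihydro-4H-chromen-4-one | CC(C)=CCC/C(C)=C/COc1ccc2c(c1)O[C@H](c1ccc(O)c(O)c1)[C@@H](O)C2=O | target

**Total step count:** 3. **Longest linear sequence:** 3 (1 → 3 → 6 → 8).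

**Three steps most likely to fail**

Step 2 (the proposed new electrochemical ring closure). Three things can go wrong:
- the o-quinone 4 may tautomerise too slowly to 5;
- 5 may tautomerise further to the achiral α-hydroxychalcone/1,2-diketone, which destroys C3;
- the catechol of 6 may be over-oxidised, leading on to the flavonol.

Fallback with known chemistry, setting out from 3 and coming back at 6. The catechol of 3 is masked with 2,2-dimethoxypropane and catalytic TsOH in refluxing toluene to give (2R)-1-(2,4-dihydroxyphenyl)-3-(2,2-dimethyl-1,3-benzodioxol-5-yl)-2-hydroxypropan-1-one F4. DDQ (1.2 equiv, dioxane, rt) then abstracts the benzylic hydride para to the ring oxygen, and the cation is trapped by the 2'-OH, as in the known DDQ cyclisation of 1,3-diarylpropanes to flavans. This gives 2,3-trans (2R,3R)-2-(2,2-dimethyl-1,3-benzodioxol-5-yl)-3,7-dihydroxy-2,3-dihydro-4H-chromen-4-one F5. TFA–H2O (9:1, 0 °C to rt) removes the acetonide and returns 6.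

Step 1 (C-acylation with an unprotected α-hydroxy acid). The acid may react sluggishly, may close onto its own ring to an indanone, or the α-carbinol may partly racemise by enolisation of the Lewis-acid-bound ketone; the ee of 3 is checked by chiral HPLC. Fallback, setting out from 1 and coming back at 3:
- 1 is treated with 2,2-dimethoxypropane and catalytic TsOH in refluxing toluene (MeOH removed) to give the bis-acetonide (5R)-5-[(2,2-dimethyl-1,3-benzodioxol-5-yl)methyl]-2,2-dimethyl-1,3-dioxolan-4-one F1.
- Commercial 4-bromoresorcinol is protected with MOMCl and iPr2NEt in CH2Cl2 as 1-bromo-2,4-bis(methoxymethoxy)benzene F2.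
- F2 undergoes Br/Li exchange (n-BuLi, THF, −78 °C) and the aryllithium adds once to the dioxolanone carbonyl of F1. Aqueous work-up collapses the hemiketal to (2R)-1-[2,4-bis(methoxymethoxy)phenyl]-3-(2,2-dimethyl-1,3-benzodioxol-5-yl)-2-hydroxypropan-1-one F3, without touching the stereocentre.
- 3 M HCl in THF–H2O at 50 °C removes both MOM groups and the acetonide and returns 3.

Step 3 (site-selective 7-O-geranylation beside a free catechol). Competing 4'-O- or bis-alkylation and base-induced C2 epimerisation are the risks. Fallback, setting out from 6 and coming back at 8: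
- Ac2O/pyridine gives (2R,3R)-3,7,3',4'-tetra-O-acetylfustin F6.
- PhSH and imidazole in NMP at 0 °C remove only the most activated 7-O-acetyl group, giving (2R,3R)-3,3',4'-tri-O-acetylfustin F7.
- Mitsunobu etherification of the single free phenol with geraniol (PPh3, DIAD, THF, 0 °C) gives (2R,3R)-3,3',4'-tri-O-acetyl-7-O-geranylfustin F8.
- Catalytic K2CO3 in MeOH at 0 °C removes the three acetates and returns 8.

**Further compounds**
F1 | step 1 | (5R)-5-[(2,2-dimethyl-1,3-benzodioxol-5-yl)methyl]-2,2-dimethyl-1,3-dioxolan-4-one | O=C1OC(C)(C)O[C@@H]1Cc1ccc2OC(C)(C)Oc2c1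
F2 | step 1 | 1-bromo-2,4-bis(methoxymethoxy)benzene | COCOc1ccc(Br)c(OCOC)c1
F3 | step 1 | (2R)-1-[2,4-bis(methoxymethoxy)phenyl]-3-(2,2-dimethyl-1,3-benzodioxol-5-yl)-2-hydroxypropan-1-one | O=C([C@H](O)Cc1ccc2OC(C)(C)Oc2c1)c1ccc(OCOC)cc1OCOC
F4 | step 2 | (2R)-1-(2,4-dihydroxyphenyl)-3-(2,2-dimethyl-1,3-benzodioxol-5-yl)-2-hydroxypropan-1-one | O=C([C@H](O)Cc1ccc2OC(C)(C)Oc2c1)c1ccc(O)cc1O
F5 | step 2 | (2R,3R)-2-(2,2-dimethyl-1,3-benzodioxol-5-yl)-3,7-dihydroxy-2,3-dihydro-4H-chromen-4-one | Oc1ccc2c(c1)O[C@H](c1ccc3OC(C)(C)Oc3c1)[C@@H](O)C2=O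
F6 | step 3 | (2R,3R)-3,7,3',4'-tetra-O-acetylfustin | CC(=O)Oc1ccc2c(c1)O[C@H](c1ccc(OC(C)=O)c(OC(C)=O)c1)[C@@H](OC(C)=O)C2=O
F7 | step 3 | (2R,3R)-3,3',4'-tri-O-acetylfustin (7-OH free) | Oc1ccc2c(c1)O[C@H](c1ccc(OC(C)=O)c(OC(C)=O)c1)[C@@H](OC(C)=O)C2=O
F8 | step 3 | (2R,3R)-3,3',4'-tri-O-acetyl-7-O-geranylfustin | CC(C)=CCC/C(C)=C/COc1ccc2c(c1)O[C@H](c1ccc(OC(C)=O)c(OC(C)=O)c1)[C@@H](OC(C)=O)C2=O
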